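Everything rests on cutting the C2–C3 bond of the ten-membered carbocycle (C1 ester carbinol, C2 free carbinol, C3 CH–CH3, C4–C7 furanone carbons, C8 CH2, C9/C10 lactone CH–O/CH). C3 is the γ-carbon of the furanone vinylogous ester (C6=O, C5=C4) and C2 a carbinol, so the bond is a vinylogous aldol bond. One operation closes the carbocycle across the existing furanone and sets C2 and C3. The substrate is an open chain: the silyl dienol ether of a 5-ethyl-3(2H)-furanone joined through C8, silyloxy C9 and C10 (carrying the protected 2-propen-1-ol unit) to an α-PMB-oxy aldehyde (C1, C2).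

Key step: step 17

Remark (numbering): C11 is the alkene carbon on C10, C12 its CH2–O carbon (the lactone carbonyl carbon of the target) and C13 the exocyclic methylene carbon; O1, O2, O9 and O12 are the oxygens on C1, C2, C9 and C12.
Remark (assumption): the carbinol carbon of 7 and the acetal carbon of 20–22 form as epimer mixtures and are carried as such, since both centres disappear (steps 5 and 15).
Remark (precursor design): in the cyclisation substrate O12 carries TIPS instead of TBS so that it survives the acidic acetal exchange of step 13; the skeleton is unchanged.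

Step 1
Reactants: 1 (R)-citramalic acid
Product: 2 2-[(4R)-2,2,4-trimethyl-5-oxo-1,3-dioxolan-4-yl]acetic acid
Conditions: Me2C(OMe)2, TsOH (cat.), CH2Cl2, rt
Reagents that add atoms: 2,2-dimethoxypropane, COC(C)(C)OC
Why: Acid-catalysed acetalisation ties the tertiary hydroxyl and the neighbouring carboxyl group into the five-membered dioxolanone (acetonide of an α-hydroxy acid) and leaves the CH2CO2H arm free, without touching the C7 stereocentre.

Step 2
Reactants: 2 2-[(4R)-2,2,4-trimethyl-5-oxo-1,3-dioxolan-4-yl]acetic acid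
Product: 3 (5R)-5-(2-hydroxyethyl)-2,2,5-trimethyl-1,3-dioxolan-4-one
Conditions: BH3·SMe2, THF, 0 °C → rt; aqueous work-up
Reagents that add atoms: none
Why: Chemoselective borane reduction of the free carboxylic acid (through the acyloxyborane) in the presence of the ester-type dioxolanone.

Step 3
Reactants: 3 (5R)-5-(2-hydroxyethyl)-2,2,5-trimethyl-1,3-dioxolan-4-one
Product: 4 2-[(4R)-2,2,4-trimethyl-5-oxo-1,3-dioxolan-4-yl]acetaldehyde
Conditions: Dess–Martin periodinane, pyridine, CH2Cl2, 0 °C → rt
Reagents that add atoms: none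
Why: Dess–Martin oxidation of the primary alcohol stops at the aldehyde under buffered conditions that should neither open the dioxolanone nor cause lactonisation.

Step 4
Reactants: 5 (R)-2,2-dimethyl-1,3-dioxolane-4-carbaldehyde; 6 methyl acrylate
Product: 7 methyl 2-{[(4R)-2,2-dimethyl-1,3-dioxolan-4-yl](hydroxy)methyl}prop-2-enoate (both carbinol epimers)
Conditions: DABCO (0.5 equiv), 1,4-dioxane/H2O, rt
Reagents that add atoms: none
Why: Morita–Baylis–Hillman reaction; the new carbinol centre should form as an epimer mixture, which is harmless because it becomes sp2 in step 5, and the dioxolane centre is not affected.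

Step 5
Reactants: 7 Baylis–Hillman adduct
Product: 8 methyl (2Z)-2-(bromomethyl)-3-[(4S)-2,2-dimethyl-1,3-dioxolan-4-yl]prop-2-enoate
Conditions: NBS, Me2S, CH2Cl2, 0 °C → rt
Reagents that add atoms: N-bromosuccinimide, O=C1CCC(=O)N1Br
Why: Corey–Kim-type activation of the allylic alcohol as its alkoxysulfonium salt and SN2′ attack of bromide (allylic transposition) should give the thermodynamically favoured (Z)-2-(bromomethyl)enoate, both carbinol epimers converging on one product.

Step 6
Reactants: 8 (Z)-bromo ester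
Product: 9 (2Z)-2-(bromomethyl)-3-[(4S)-2,2-dimethyl-1,3-dioxolan-4-yl]prop-2-en-1-ol
Conditions: i-Bu2AlH (2.2 equiv), CH2Cl2, −78 °C; Rochelle salt
Reagents that add atoms: none
Why: 1,2-Reduction of the conjugated ester by DIBAL-H at low temperature, which leaves the allylic bromide and the acetonide untouched.

Step 7
Reactants: 9 bromo allylic alcohol
Product: 10 {[(2Z)-2-(bromomethyl)-3-[(4S)-2,2-dimethyl-1,3-dioxolan-4-yl]prop-2-en-1-yl]oxy}tri(propan-2-yl)silane
Conditions: i-Pr3SiOTf, 2,6-lutidine, CH2Cl2, −78 °C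
Reagents that add atoms: triisopropylsilyl trifluoromethanesulfonate, CC(C)[Si](OS(=O)(=O)C(F)(F)F)(C(C)C)C(C)C
Why: Silylation of the primary allylic alcohol with a silyl triflate and a hindered base avoids N-alkylation by the allylic bromide, and TIPS is chosen because it must outlast step 13.

Step 8
Reactants: 4 2-[(4R)-2,2,4-trimethyl-5-oxo-1,3-dioxolan-4-yl]acetaldehyde; 10 allylic bromide (TIPS ether)
Product: 12 homoallylic alcohol (C9 OH; dioxolanone at C6/C7; C12 OTIPS; C1/C2 acetonide), via allylchromium dichloride 11 (not isolated)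
Conditions: CrCl2 (4 equiv), THF, 0 °C → rt; aq. NH4Cl
Reagents that add atoms: none
Why: Nozaki–Hiyama allylation: the allylchromium reagent (trivalent chromium) adds through its γ-carbon C10 in a chair transition state in which the chromium ligands force the C1 substituent equatorial whatever the bromide geometry, giving the anti C9/C10 relationship of the trans-lactone series (an ester-bearing reagent would give the syn series and is avoided), while allylic 1,3-strain with the cis CH2OTIPS group turns the C1–H bond into the alkene plane and the aldehyde should attack anti to the C1–O bond, which sets C10 and hence C9 relative to the glyceraldehyde-derived C1.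

Step 9
Reactants: 12 homoallylic alcohol
Product: 13 C9 tert-butyldimethylsilyl ether of 12
Conditions: TBSOTf, 2,6-lutidine, CH2Cl2, −78 °C
Reagents that add atoms: tert-butyldimethylsilyl trifluoromethanesulfonate, CC(C)(C)[Si](C)(C)OS(=O)(=O)C(F)(F)F
Why: Silyl triflate silylation of the hindered secondary alcohol, done at once so that the C9 hydroxyl cannot attack the dioxolanone carbonyl; ketals and the TIPS ether are stable to these conditions.

Step 10
Reactants: 13 C9 silyl ether
Product: 14 Weinreb amide at C6 with free tertiary C7 hydroxyl (C9 OTBS; C12 OTIPS; C1/C2 acetonide)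
Conditions: MeNH(OMe)·HCl, i-PrMgCl, THF, −20 → 0 °C
Reagents that add atoms: N,O-dimethylhydroxylamine hydrochloride, CNOC.Cl
Why: Aminolysis of the activated acetal-type ester by the magnesium amide of N,O-dimethylhydroxylamine opens the dioxolanone with loss of acetone and gives the α-hydroxy Weinreb amide without touching C7.

Step 11
Reactants: 14 Weinreb amide; 15 but-1-yne
Product: 17 α′-hydroxy ynone (C7 OH; C6 ketone; C5≡C4 bearing ethyl), via 1-butynyllithium 16 (not isolated)
Conditions: n-BuLi, THF, −78 °C; then 14, −78 → −20 °C; aq. NH4Cl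
Reagents that add atoms: none
Why: Weinreb ketone synthesis: the alkynyllithium (in excess, the tertiary hydroxyl being deprotonated first) adds once and the chelated tetrahedral intermediate collapses to the ynone only on work-up.

Step 12
Reactants: 17 α′-hydroxy ynone
Product: 18 2,2-disubstituted 5-ethyl-3(2H)-furanone (C9 OTBS; C12 OTIPS; C1/C2 acetonide)
Conditions: (4-CF3C6H4)3PAuCl (2 mol %), AgOTf (2 mol %), toluene, rt
Reagents that add atoms: none
Why: Gold-catalysed 5-endo-dig cycloisomerisation of the α′-hydroxy ynone (intramolecular oxa-Michael addition of the tertiary hydroxyl to the activated alkyne) should give the furanone under neutral conditions.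

Step 13
Reactants: 18 furanone acetonide
Product: 20 4-methoxybenzylidene acetal of the C1/C2 diol (acetal epimers), via diol 19 (not isolated)
Conditions: PPTS (cat.), MeOH, 45 °C; evaporate; then 4-MeOC6H4CH(OMe)2, PPTS (cat.), CH2Cl2, rt
Reagents that add atoms: 4-methoxybenzaldehyde dimethyl acetal, COc1ccc(cc1)C(OC)OC
Why: Acid-catalysed methanolysis of the terminal acetonide and re-acetalisation of the 1,2-diol (transacetalisation), the secondary TBS and primary TIPS ethers being stable to PPTS; the new acetal carbon is an inconsequential epimer mixture that becomes a CH2 group in step 15.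

Step 14
Reactants: 20 4-methoxybenzylidene acetal
Product: 22 tert-butyldimethylsilyl dienol ether ((Z)-2-ethylidene-4-silyloxy-2,5-dihydrofuran), via lithium dienolate 21 (not isolated)
Conditions: LiN(SiMe3)2, THF, −78 °C; then TBSOTf, −78 °C; Et3N, pH 7 buffer
Reagents that add atoms: tert-butyldimethylsilyl trifluoromethanesulfonate, CC(C)(C)[Si](C)(C)OS(=O)(=O)C(F)(F)F
Why: Kinetic γ-deprotonation of the 5-ethylfuranone (C7 is quaternary, so the ethyl CH2 is the only acidic site) and O-silylation of the extended dienolate by the hard silyl triflate; the (Z)-ethylidene isomer is expected because the methyl group avoids allylic strain with the C5 hydrogen.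

Step 15
Reactants: 22 silyl dienol ether
Product: 23 C2 primary alcohol with PMB ether on O1
Conditions: i-Bu2AlH (5 equiv), CH2Cl2, −78 → 0 °C; Rochelle salt
Reagents that add atoms: none
Why: Regioselective reductive opening of the 4-methoxybenzylidene acetal: the alane coordinates the less hindered primary oxygen and delivers hydride to the acetal carbon, which leaves the PMB ether on the secondary O1 and frees the C2 alcohol, while the silyl dienol ether masks the furanone carbonyl against hydride.

Step 16
Reactants: 23 primary alcohol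
Product: 24 cyclisation substrate (C2 aldehyde; C1 OPMB; C9 OTBS; C12 OTIPS; silyl dienol ether)
Conditions: (n-Pr)4N[RuO4] (5 mol %), N-methylmorpholine N-oxide, 4 Å molecular sieves, CH2Cl2, 0 °C
Reagents that add atoms: none
Why: Ley–Griffith oxidation of the primary alcohol under neutral anhydrous conditions, which should spare the acid-labile dienol ether and not epimerise the α-alkoxy aldehyde at C1; the aldehyde is used at once.

Step 17
Reactants: 24 cyclisation substrate
Product: 25 furanone-bridged ten-membered carbocycle with free C2 hydroxyl (C1 OPMB; C9 OTBS; C12 OTIPS)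
Conditions: MgBr2·OEt2 (3 equiv), CH2Cl2, −78 → −20 °C, slow addition of 24 to a final concentration of 1 mM; aq. NaHCO3
Reagents that add atoms: none
Why: Proposed new method: MgBr2·OEt2 should clamp the aldehyde oxygen and the PMB-ether oxygen on C1 in a five-membered chelate, and the terminal carbon C3 of the 2-ethylidene-4-silyloxy-2,5-dihydrofuran then adds to the activated carbonyl through an open transition state, with loss of the silyl group as its bromide and return of the furanone vinylogous ester. The closest known reaction types are the intermolecular γ-aldol additions of 5-alkyl-3(2H)-furanone dienolates to aldehydes and chelation-controlled (vinylogous) Mukaiyama aldol additions to α-alkoxy aldehydes; their intramolecular use to close a medium ring on this substrate class is not known. The ten-membered carbocycle closes in a 10-exo-trig mode by attack of the γ-carbon on the aldehyde carbon, the flat dihydrofuran and the quaternary C7 pre-folding the tether. C2 should be set by the chelate (attack on the carbonyl face away from the C10 branch gives the 1,2-syn diol pattern) and C3 by the (Z)-ethylidene geometry in the antiperiplanar open transition state. The step needs γ- over α-attack (attack through C5 would give a strained eight-membered ring and a non-conjugated product, so the extended dienol ether should react at C3), ring closure over oligomerisation (high dilution, slow addition) and no enolisation of the α-alkoxy aldehyde (mild Lewis acid, no base).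

Step 18
Reactants: 25 macrocyclic C2 alcohol
Product: 26 C2 tert-butyldimethylsilyl ether of 25
Conditions: TBSOTf, 2,6-lutidine, CH2Cl2, −78 → 0 °C
Reagents that add atoms: tert-butyldimethylsilyl trifluoromethanesulfonate, CC(C)(C)[Si](C)(C)OS(=O)(=O)C(F)(F)F
Why: Silyl triflate silylation of the hindered C2 hydroxyl, which also blocks retro-aldol cleavage and dehydration of the δ-hydroxy vinylogous ester in the following steps.

Step 19
Reactants: 26 C2 silyl ether
Product: 27 C1 alcohol (C2 OTBS; C9 OTBS; C12 OTIPS)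
Conditions: DDQ, CH2Cl2/pH 7 buffer, 0 °C
Reagents that add atoms: none
Why: Oxidative removal of the PMB ether by DDQ (hydride abstraction to the benzylic oxocarbenium ion and hydrolysis), to which silyl ethers, the furanone and the 1,1-disubstituted alkene are inert.

Step 20
Reactants: 27 C1 alcohol
Product: 28 C1 methacrylate
Conditions: methacrylic anhydride, DMAP, Et3N, CH2Cl2, rt
Reagents that add atoms: methacrylic anhydride, CC(=C)C(=O)OC(=O)C(C)=C
Why: DMAP-catalysed acylation of the only free hydroxyl (C1) through the acylpyridinium ion.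

Step 21
Reactants: 28 C1 methacrylate
Product: 29 triol (C2 OH; C9 OH; C12 OH)
Conditions: HF·pyridine, pyridine, THF, 0 °C → rt
Reagents that add atoms: none
Why: Fluoride-mediated cleavage of the two TBS ethers and the TIPS ether under buffered, weakly acidic conditions that should not move the methacrylate from O1 to O2.

Step 22
Reactants: 29 triol
Product: 32 CNP0195404.1 (target), via enal 30 (not isolated), via lactol 31 (not isolated)
Conditions: MnO2 (excess), CH2Cl2, rt
Reagents that add atoms: none
Why: Oxidative lactonisation of the 2-methylene-1,4-diol: MnO2 oxidises only the allylic primary alcohol to the enal, the C9 hydroxyl closes the fused five-membered lactol (the C2 hydroxyl could only form a bridged six-membered one) and the allylic lactol is oxidised on to the α-methylene-γ-butyrolactone, with no stereocentre affected.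

Compound list
1 | (R)-citramalic acid, (2R)-2-hydroxy-2-methylbutanedioic acid | C[C@@](O)(CC(=O)O)C(=O)O | starting material
2 | 2-[(4R)-2,2,4-trimethyl-5-oxo-1,3-dioxolan-4-yl]acetic acid | OC(=O)C[C@@]1(C)OC(C)(C)OC1=O | intermediate
3 | (5R)-5-(2-hydroxyethyl)-2,2,5-trimethyl-1,3-dioxolan-4-one | OCC[C@@]1(C)OC(C)(C)OC1=O | intermediate
4 | 2-[(4R)-2,2,4-trimethyl-5-oxo-1,3-dioxolan-4-yl]acetaldehyde | O=CC[C@@]1(C)OC(C)(C)OC1=O | intermediate
5 | (R)-2,2-dimethyl-1,3-dioxolane-4-carbaldehyde | CC1(C)OC[C@H](C=O)O1 | starting material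
6 | methyl acrylate | C=CC(=O)OC | starting material
7 | methyl 2-{[(4R)-2,2-dimethyl-1,3-dioxolan-4-yl](hydroxy)methyl}prop-2-enoate (both carbinol epimers) | CC1(C)OC[C@H](C(O)C(=C)C(=O)OC)O1 | intermediate
8 | methyl (2Z)-2-(bromomethyl)-3-[(4S)-2,2-dimethyl-1,3-dioxolan-4-yl]prop-2-enoate | CC1(C)OC[C@H](/C=C(\CBr)C(=O)OC)O1 | intermediate
9 | (2Z)-2-(bromomethyl)-3-[(4S)-2,2-dimethyl-1,3-dioxolan-4-yl]prop-2-en-1-ol | CC1(C)OC[C@H](/C=C(\CBr)CO)O1 | intermediate
10 | {[(2Z)-2-(bromomethyl)-3-[(4S)-2,2-dimethyl-1,3-dioxolan-4-yl]prop-2-en-1-yl]oxy}tri(propan-2-yl)silane | CC1(C)OC[C@H](/C=C(\CBr)CO[Si](C(C)C)(C(C)C)C(C)C)O1 | intermediate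
11 | allylchromium dichloride formed from 10 (trivalent chromium; alkene geometry mobile; not isolated) | CC1(C)OC[C@H](C=C(C[Cr](Cl)Cl)CO[Si](C(C)C)(C(C)C)C(C)C)O1 | intermediate
12 | (5R)-5-{(2S,3R)-3-[(4S)-2,2-dimethyl-1,3-dioxolan-4-yl]-2-hydroxy-4-({[tri(propan-2-yl)silyl]oxy}methyl)pent-4-en-1-yl}-2,2,5-trimethyl-1,3-dioxolan-4-one (C9 alcohol) | CC1(C)OC[C@H]([C@H](C(=C)CO[Si](C(C)C)(C(C)C)C(C)C)[C@@H](O)C[C@@]2(C)OC(C)(C)OC2=O)O1 | intermediate
13 | C9 tert-butyldimethylsilyl ether of 12 | CC1(C)OC[C@H]([C@H](C(=C)CO[Si](C(C)C)(C(C)C)C(C)C)[C@@H](O[Si](C)(C)C(C)(C)C)C[C@@]2(C)OC(C)(C)OC2=O)O1 | intermediate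
14 | N-methoxy-N-methyl amide at C6 with free tertiary C7 hydroxyl (C9 OTBS, C12 OTIPS, C1/C2 acetonide) | CC1(C)OC[C@H]([C@H](C(=C)CO[Si](C(C)C)(C(C)C)C(C)C)[C@@H](O[Si](C)(C)C(C)(C)C)C[C@@](C)(O)C(=O)N(C)OC)O1 | intermediate
15 | but-1-yne | CCC#C | starting material
16 | 1-butynyllithium (not isolated) | [Li]C#CCC | intermediate
17 | α′-hydroxy ynone: C7 tertiary alcohol, C6 ketone, but-1-ynyl group (C9 OTBS, C12 OTIPS, C1/C2 acetonide) | CC1(C)OC[C@H]([C@H](C(=C)CO[Si](C(C)C)(C(C)C)C(C)C)[C@@H](O[Si](C)(C)C(C)(C)C)C[C@@](C)(O)C(=O)C#CCC)O1 | intermediate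
18 | 5-ethyl-2-methyl-3(2H)-furanone carrying the C8–C2 chain at C7 (C9 OTBS, C12 OTIPS, C1/C2 acetonide) | CC1(C)OC[C@H]([C@H](C(=C)CO[Si](C(C)C)(C(C)C)C(C)C)[C@@H](O[Si](C)(C)C(C)(C)C)C[C@@]2(C)OC(CC)=CC2=O)O1 | intermediate
19 | C1,C2-diol obtained from 18 (not isolated) | OC[C@@H](O)[C@H](C(=C)CO[Si](C(C)C)(C(C)C)C(C)C)[C@@H](O[Si](C)(C)C(C)(C)C)C[C@@]1(C)OC(CC)=CC1=O | intermediate
20 | 4-methoxybenzylidene acetal of diol 19 (acetal epimers) | COc1ccc(cc1)C1OC[C@H]([C@H](C(=C)CO[Si](C(C)C)(C(C)C)C(C)C)[C@@H](O[Si](C)(C)C(C)(C)C)C[C@@]2(C)OC(CC)=CC2=O)O1 | intermediate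
21 | lithium dienolate of 20 (not isolated) | COc1ccc(cc1)C1OC[C@H]([C@H](C(=C)CO[Si](C(C)C)(C(C)C)C(C)C)[C@@H](O[Si](C)(C)C(C)(C)C)C[C@@]2(C)O/C(=C\C)C=C2O[Li])O1 | intermediate
22 | tert-butyldimethylsilyl dienol ether of 20, (Z)-2-ethylidene-4-silyloxy-2,5-dihydrofuran | COc1ccc(cc1)C1OC[C@H]([C@H](C(=C)CO[Si](C(C)C)(C(C)C)C(C)C)[C@@H](O[Si](C)(C)C(C)(C)C)C[C@@]2(C)O/C(=C\C)C=C2O[Si](C)(C)C(C)(C)C)O1 | intermediate
23 | C2 primary alcohol with PMB ether on O1 (C9 OTBS, C12 OTIPS, silyl dienol ether) | OC[C@@H](OCc1ccc(OC)cc1)[C@H](C(=C)CO[Si](C(C)C)(C(C)C)C(C)C)[C@@H](O[Si](C)(C)C(C)(C)C)C[C@@]2(C)O/C(=C\C)C=C2O[Si](C)(C)C(C)(C)C | intermediate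
24 | cyclisation substrate: furanone silyl dienol ether with tethered C2 aldehyde (C1 OPMB, C9 OTBS, C12 OTIPS) | O=C[C@@H](OCc1ccc(OC)cc1)[C@H](C(=C)CO[Si](C(C)C)(C(C)C)C(C)C)[C@@H](O[Si](C)(C)C(C)(C)C)C[C@@]2(C)O/C(=C\C)C=C2O[Si](C)(C)C(C)(C)C | intermediate
25 | furanone-bridged ten-membered carbocycle with free C2 hydroxyl (C1 OPMB, C9 OTBS, C12 OTIPS) | COc1ccc(CO[C@@H]2[C@@H](O)[C@H](C)C3=CC(=O)[C@@](C)(C[C@H](O[Si](C)(C)C(C)(C)C)[C@H]2C(=C)CO[Si](C(C)C)(C(C)C)C(C)C)O3)cc1 | intermediate
26 | C2 tert-butyldimethylsilyl ether of 25 | COc1ccc(CO[C@@H]2[C@@H](O[Si](C)(C)C(C)(C)C)[C@H](C)C3=CC(=O)[C@@](C)(C[C@H](O[Si](C)(C)C(C)(C)C)[C@H]2C(=C)CO[Si](C(C)C)(C(C)C)C(C)C)O3)cc1 | intermediate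
27 | C1 alcohol (C2 OTBS, C9 OTBS, C12 OTIPS) | O[C@@H]1[C@@H](O[Si](C)(C)C(C)(C)C)[C@H](C)C2=CC(=O)[C@@](C)(C[C@H](O[Si](C)(C)C(C)(C)C)[C@H]1C(=C)CO[Si](C(C)C)(C(C)C)C(C)C)O2 | intermediate
28 | C1 methacrylate (C2 OTBS, C9 OTBS, C12 OTIPS) | C=C(C)C(=O)O[C@@H]1[C@@H](O[Si](C)(C)C(C)(C)C)[C@H](C)C2=CC(=O)[C@@](C)(C[C@H](O[Si](C)(C)C(C)(C)C)[C@H]1C(=C)CO[Si](C(C)C)(C(C)C)C(C)C)O2 | intermediate
29 | triol: C1 methacrylate with free C2, C9 and C12 hydroxyls | C=C(C)C(=O)O[C@@H]1[C@@H](O)[C@H](C)C2=CC(=O)[C@@](C)(C[C@H](O)[C@H]1C(=C)CO)O2 | intermediate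
30 | enal: C12 aldehyde of 29 (not isolated) | C=C(C)C(=O)O[C@@H]1[C@@H](O)[C@H](C)C2=CC(=O)[C@@](C)(C[C@H](O)[C@H]1C(=C)C=O)O2 | intermediate
31 | lactol between O9 and C12 (lactol epimers; not isolated) | C=C(C)C(=O)O[C@@H]1[C@@H](O)[C@H](C)C2=CC(=O)[C@@](C)(C[C@@H]3OC(O)C(=C)[C@@H]13)O2 | intermediate
32 | CNP0195404.1 | C=C(C)C(=O)O[C@@H]1[C@@H](O)[C@H](C)C2=CC(=O)[C@@](C)(C[C@@H]3OC(=O)C(=C)[C@@H]13)O2 | target

Total step count: 22. Longest linear sequence: 19 steps (5 → 32, steps 4–22).

Steps most likely to fail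

1. Step 17. Intermolecular aldol addition (oligomerisation) may overtake ring closure. The silyl group may also be lost before C–C bond formation, returning the unreactive furanone, or the chelate may not hold in the medium-ring transition state, so that the wrong carbonyl face is attacked. Fallback (known reactions only; sets out from 3 and 10, returns at 26): the order of the two skeletal bonds is reversed, C2–C3 being made between two molecules and the ring closed at C9–C10.
   - Furanone half: dioxolanone 3 is opened with Me(MeO)NMgCl to (2R)-2,4-dihydroxy-N-methoxy-N,2-dimethylbutanamide F1. Excess 1-butynyllithium gives (3R)-1,3-dihydroxy-3-methyloct-5-yn-4-one F2, and gold catalysis as in step 12 gives (2R)-5-ethyl-2-(2-hydroxyethyl)-2-methylfuran-3(2H)-one F3.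
   - Aldehyde half: bromide 10 is transacetalised (4-MeOC6H4CH(OMe)2, CSA, CH2Cl2) to its 4-methoxybenzylidene acetal analogue F4. This is opened with i-Bu2AlH (−78 → −20 °C) to (2S,3Z)-4-(bromomethyl)-2-[(4-methoxyphenyl)methoxy]-5-{[tri(propan-2-yl)silyl]oxy}pent-3-en-1-ol F5 and oxidised (Dess–Martin periodinane, pyridine) to the corresponding pent-3-enal F6.
   - Union and ring closure: the dianion of F3 (LDA, 2.1 equiv, THF, −78 °C) adds through its γ-carbon to F6 precomplexed with MgBr2·OEt2, the established γ-aldol reaction of 5-alkyl-3(2H)-furanone dienolates run under chelation control. Quenching cold should give the open-chain aldol adduct F7. TEMPO/PhI(OAc)2 oxidises only the primary alcohol, to the hydroxy aldehyde F8. An intramolecular Nozaki–Hiyama allylation (CrCl2, THF, high dilution), a standard closure of ten-membered germacranolide rings, should give the macrocyclic C2,C9-diol F9. TBSOTf/2,6-lutidine (2.5 equiv) silylates both hydroxyls to give 26.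

2. Step 8. 1,2-Induction from C1 may be weak or reversed, so that the aldehyde adds to the other face of the allylchromium reagent and the C9,C10-bis-epimer forms. Acyl transfer from the dioxolanone to the new C9 oxygen is a second risk. Fallback (sets out from 4 and 10, returns at 12): stereocontrol is handed from the reagent's own stereocentre to an external chiral controller. A catalytic enantioselective Nozaki–Hiyama allylation is used (CrCl2 10 mol %, chiral tridentate bis(oxazolinyl)carbazole ligand, Mn powder, TMSCl, i-Pr2NEt, THF, rt), with the ligand enantiomer chosen in the matched sense. The catalyst fixes the aldehyde face (C9), and the anti-selective chair arrangement then fixes C10 whatever the intrinsic bias of C1. The product is released from the metal as the trimethylsilyl ether of 12 F10, which dilute HCl in THF hydrolyses to 12.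

3. Step 15. Hydride may be delivered to the wrong acetal C–O bond (PMB ether ending on O2), or the silyl dienol ether may erode during the long exposure to the Lewis-acidic alane on warming. Fallback (sets out from 19, isolated instead of being carried on, returns at 23): the two oxygens are differentiated stepwise and the alane is used only at −78 °C. PivCl/pyridine (0 °C) acylates the primary hydroxyl to the C2 pivalate of diol 19 F11. 4-Methoxybenzyl trichloroacetimidate with La(OTf)3 (cat.) gives the C1 PMB ether of the pivalate F12. LiN(SiMe3)2 then TBSOTf as in step 14 gives the silyl dienol ether of the PMB-protected pivalate F13. i-Bu2AlH (2.5 equiv, CH2Cl2, −78 °C) removes the pivalate to give 23.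

Further compounds
F1 | step 17 | (2R)-2,4-dihydroxy-N-methoxy-N,2-dimethylbutanamide | OCC[C@@](C)(O)C(=O)N(C)OC
F2 | step 17 | (3R)-1,3-dihydroxy-3-methyloct-5-yn-4-one | OCC[C@@](C)(O)C(=O)C#CCC
F3 | step 17 | (2R)-5-ethyl-2-(2-hydroxyethyl)-2-methylfuran-3(2H)-one | OCC[C@@]1(C)OC(CC)=CC1=O
F4 | step 17 | 4-methoxybenzylidene acetal analogue of 10 (acetal epimers) | COc1ccc(cc1)C1OC[C@H](/C=C(\CBr)CO[Si](C(C)C)(C(C)C)C(C)C)O1
F5 | step 17 | (2S,3Z)-4-(bromomethyl)-2-[(4-methoxyphenyl)methoxy]-5-{[tri(propan-2-yl)silyl]oxy}pent-3-en-1-ol | OC[C@@H](OCc1ccc(OC)cc1)/C=C(\CBr)CO[Si](C(C)C)(C(C)C)C(C)C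
F6 | step 17 | (2S,3Z)-4-(bromomethyl)-2-[(4-methoxyphenyl)methoxy]-5-{[tri(propan-2-yl)silyl]oxy}pent-3-enal | O=C[C@@H](OCc1ccc(OC)cc1)/C=C(\CBr)CO[Si](C(C)C)(C(C)C)C(C)C
F7 | step 17 | open-chain γ-aldol adduct (free C2 and C9 hydroxyls, C1 OPMB, allylic bromide, C12 OTIPS) | OCC[C@@]1(C)OC(=CC1=O)[C@@H](C)[C@H](O)[C@@H](OCc2ccc(OC)cc2)/C=C(\CBr)CO[Si](C(C)C)(C(C)C)C(C)C
F8 | step 17 | C9 aldehyde of the open-chain aldol adduct | O=CC[C@@]1(C)OC(=CC1=O)[C@@H](C)[C@H](O)[C@@H](OCc2ccc(OC)cc2)/C=C(\CBr)CO[Si](C(C)C)(C(C)C)C(C)C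
F9 | step 17 | macrocyclic C2,C9-diol (C1 OPMB, C12 OTIPS) | COc1ccc(CO[C@@H]2[C@@H](O)[C@H](C)C3=CC(=O)[C@@](C)(C[C@H](O)[C@H]2C(=C)CO[Si](C(C)C)(C(C)C)C(C)C)O3)cc1
F10 | step 8 | trimethylsilyl ether of 12 | CC1(C)OC[C@H]([C@H](C(=C)CO[Si](C(C)C)(C(C)C)C(C)C)[C@@H](O[Si](C)(C)C)C[C@@]2(C)OC(C)(C)OC2=O)O1
F11 | step 15 | C2 pivalate of diol 19 | CC(C)(C)C(=O)OC[C@@H](O)[C@H](C(=C)CO[Si](C(C)C)(C(C)C)C(C)C)[C@@H](O[Si](C)(C)C(C)(C)C)C[C@@]1(C)OC(CC)=CC1=O
F12 | step 15 | C1 PMB ether of the pivalate | CC(C)(C)C(=O)OC[C@@H](OCc1ccc(OC)cc1)[C@H](C(=C)CO[Si](C(C)C)(C(C)C)C(C)C)[C@@H](O[Si](C)(C)C(C)(C)C)C[C@@]2(C)OC(CC)=CC2=O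
F13 | step 15 | tert-butyldimethylsilyl dienol ether of the PMB-protected pivalate | CC(C)(C)C(=O)OC[C@@H](OCc1ccc(OC)cc1)[C@H](C(=C)CO[Si](C(C)C)(C(C)C)C(C)C)[C@@H](O[Si](C)(C)C(C)(C)C)C[C@@]2(C)O/C(=C\C)C=C2O[Si](C)(C)C(C)(C)C
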